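Remark on the chemistry: the target SMILES has no stereocentre and no configurationally free double bond (C3=C4 lies in the pyran ring), so the "single enantiomer" is the achiral compound itself and no stereocontrol is needed.

## Analysis of the target

13 is a 2,2-dimethyl-2H-chromene: a benzene ring (C4a, C5, C6, C7, C8, C8a) fused to a 2H-pyran (O1, C2 with two methyls, C3=C4). It carries OMe on C5, the 4-methoxyphenylacetyl ketone on C6, a free ketone-chelated OH on C7 and the only aromatic hydrogen of that ring on C8. With no stereogenic element, the problem is purely one of constitution. The three ring oxygens (C5, C7, C8a) form a phloroglucinol pattern in which each oxygen has a different role. The difficulty is to place them: the pyran carbon C4 must stand next to the methylated oxygen, and the acyl group between OMe and the free OH. Classical electrophilic chemistry on an acylphloroglucinol works against this, because the pyran closes next to the chelated hydroxyl and later alkylation or Lewis-acid dealkylation picks the wrong oxygen, leading to the 5-hydroxy-7-methoxy isomer. Sensitive groups are the electron-rich C3=C4 bond (acid, electrophiles, oxidants, hydrogenation), the free phenol, the enolisable benzylic ketone and the crowded 5-OMe group, the first ether to be lost to Lewis acids. The feature the route exploits is the substitution around C5: C5–OMe is flanked by two carbons that each carry a carbon substituent (C4a–C4 and C6–C=O), each followed by an oxygen-bearing carbon (C8a–O1 and C7–OH), with C8–H closing the ring, so a local mirror plane through C5 and C8 maps the pair C4a/C8a onto the pair C6/C7. Each pair is what results when an oxygen nucleophile carrying an electrophilic carbon adds across a 3-alkoxyaryne (oxygen distal, carbon next to OMe), so the benzene ring of 13 can be read as a 3-methoxy-1,4-benzdiyne captured twice.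

## Retrosynthetic reasoning

13 is cut at C6–C(=O) and C7–O together, giving the o-silylaryl triflate 10 and the commercial acid 11. The two bonds are ortho to each other and the C–C bond lies next to C5–OMe, which is the regiochemistry of a carboxylate adding to aryne 12 followed by O→C acyl transfer. This joins the two halves in the last step, uses 11 without activation, delivers the phenol free and lets the 5-OMe group decide where the acyl group goes. The forward reaction must generate 12 from 10 with fluoride in the presence of the carboxylate, add oxygen at C7, and move the acyl group to C6 before the aryl anion is protonated.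

10 is cut at C4a–C4 and C8a–O1, which removes the whole pyran ring and leads to the symmetric bis(silyl triflate) 5 and the enal 6. Forward, one aryne (7) is released from 5; the aldehyde oxygen of 6 adds distal to OMe, the formal [2+2] adduct 8 opens to the o-quinone methide 9, and oxa-6π closure gives the chromene. The cut is made here because it puts the pyran carbon next to OMe, the orientation that phenol chemistry refuses. In 5 the two SiMe3/OTf pairs are mirror images, so whichever pair reacts first leads to 10. The forward reaction must trigger only one pair and favour capture by the weakly nucleophilic carbonyl oxygen.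

5 is cut at its two C–Si and two O–S bonds, leading back through the bis(phenoxide) 4 and the bis(silyl ether) 3 to the dibromoresorcinol 2. Each silyl group migrates from oxygen to the neighbouring carbon after bromine–lithium exchange, and each freed phenoxide is triflated, so all four groups are installed in one pot with no positional choice.

2 is cut at its two C–Br bonds to give commercial 1. C4 and C6 of 1 are each ortho to one OH and para to the other, C5 is meta to both, and the molecule is symmetric, so bromination has one outcome. The 2-OMe of 1 becomes the 5-OMe of 13. The two hydroxyls of 1 are spent as triflate leaving groups; the ring oxygens of 13 at C8a and C7 come from 6 and 11.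

## Alternatives that were turned down

Alternative 1: The textbook route cuts C6–C(=O) by Friedel–Crafts or Hoesch acylation of benzene-1,3,5-triol A1 with 11 to give the trihydroxydeoxybenzoin A2. The pyran is then made by condensation of A2 with 6 and oxa-6π closure to the 5,7-dihydroxychromene A3, and a final mono-O-methylation is needed. It was turned down because both selectivities are biased against 13. In A3 the 7-OH is flanked by C8–H while the 5-OH sits between C4a and the acyl carbon, so alkylation should go to O7 and give the isomer A4. Reaching 13 would need a protect–methylate–deprotect detour, and Lewis-acid demethylation of a dimethyl ether would remove the more crowded 5-OMe. The chromenylation of A2 can also close through an ortho oxygen to give the 8-acyl chromene. The result is five to six steps with two problems that each favour the wrong isomer.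

Alternative 2: 13 can be read as a seco-isoflavone and traced to biochanin A, A5. Its 7-propargyl ether A6 would undergo a propargyl Claisen / 1,5-H shift / oxa-6π cascade to the linear pyranoisoflavone A7, methylation would give A8, and hydroxide-induced ring opening with retro-Claisen loss of C2 would release 13. The forward key step is the one-carbon excision from A8. It was turned down for three reasons:
- The skeletal bonds are those of the textbook route: the acyl–arene bond is bought with A5 and the pyran comes from a classical Claisen, so the pyranone only serves as a cyclic protecting group.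
- Everything rests on C6 versus C8 selectivity in the Claisen step, which depends only on hydrogen-bond-induced bond fixation and can leak to the angular isomer.
- A carbon is carried only to be deleted, and a start from A5, which already holds the deoxybenzoin, is close to a semisynthesis.

Alternative 3: The C6–C(=O) bond could be made by directed ortho-metalation of a preformed chromene. The 7-O-carbamate A9 would be lithiated and acylated with the N-methoxy-N-methylamide A10 to give A11, followed by carbamate cleavage. It was turned down on mechanistic grounds:
- The carbamate has two ortho positions. C8 is flanked by O1, whose in-plane lone pair is locked toward C8–H, while the 5-OMe is forced by C4a to turn its methyl toward C6. Lithiation should therefore occur at C8 and give the 8-acyl isomer A12.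
- The acidic benzylic CH2 of A10 would quench the aryllithium.
- A9 itself requires a regiodefined 5-OMe/7-O chromene, which costs several extra steps.

Key step: step 3

## Route

Step 1
Reactants: 1 2-methoxybenzene-1,3-diol (2-methoxyresorcinol)
Product: 2 4,6-dibromo-2-methoxybenzene-1,3-diol
Conditions: NBS (2.05 equiv), MeCN, 0 °C → rt, dark
Reagents that add atoms: N-bromosuccinimide, O=C1CCC(=O)N1Br
Why: Electrophilic aromatic bromination; C4 and C6 of 1 are each ortho to one OH and para to the other while C5 is meta to both, and the symmetry of 1 makes the two brominations equivalent, so 2 should form without positional isomers.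

Step 2
Reactants: 2 4,6-dibromo-2-methoxybenzene-1,3-diol
Product: 5 2-methoxy-4,6-bis(trimethylsilyl)-1,3-phenylene bis(trifluoromethanesulfonate), via bis-silyl ether 3 (not isolated), via dilithium diolate 4 (not isolated)
Conditions: HMDS, THF, 70 °C, then evaporation; n-BuLi (2.2 equiv), THF, −78 → −40 °C; Tf2O (2.4 equiv), −78 °C → rt
Reagents that add atoms: hexamethyldisilazane, C[Si](C)(C)N[Si](C)(C)C; trifluoromethanesulfonic anhydride, O=S(=O)(C(F)(F)F)OS(=O)(=O)C(F)(F)F; n-butyllithium, [Li]CCCC (its lithium appears only in intermediate 4)
Why: O-Silylation gives 3; double bromine–lithium exchange places each aryllithium ortho to an OSiMe3 group, which triggers a 1,3 O→C silyl shift (retro-Brook rearrangement) to the bis(phenoxide) 4, and triflation gives 5. This is the standard one-pot route from o-bromophenols to o-silylaryl triflates, run twice on a ring whose symmetry leaves no positional choice.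

Step 3
Reactants: 5 2-methoxy-4,6-bis(trimethylsilyl)-1,3-phenylene bis(trifluoromethanesulfonate); 6 3-methylbut-2-enal
Product: 10 5-methoxy-2,2-dimethyl-7-(trimethylsilyl)-2H-chromen-6-yl trifluoromethanesulfonate, via aryne 7 (not isolated), via benzoxete 8 (not isolated), via quinone methide 9 (not isolated)
Conditions: CsF (1.1 equiv), 6 (5 equiv), MeCN, 0 °C → rt
Reagents that add atoms: none
Why: Fluoride removes one SiMe3 group of 5 with loss of the neighbouring triflate to give aryne 7; the carbonyl oxygen of 6 adds to the aryne carbon remote from OMe, the aryl anion formed next to OMe closes onto the oxocarbenium carbon to give benzoxete 8 (formal [2+2]), 8 opens by a retro-4π process to the (Z)-o-quinone methide 9, and 9 cyclises to the 2H-pyran ring of 10. The closest known reaction type is the 2H-chromene annulation of arynes with α,β-unsaturated aldehydes, which shares its benzoxete/o-quinone methide manifold with the insertion of arynes into formamide C=O bonds. The pyran ring is closed by a thermal disrotatory oxa-6π electrocyclisation of the 1-oxatriene O=C8a–C4a=C4–C3=C2 (O1–C2 bond formed), driven by rearomatisation, as in classical phenol–enal chromene syntheses. No stereocentre is created, since C2 carries two methyl groups and 8 is a transient racemate. Regioselectivity comes from the methoxy group: 7 is a 3-alkoxyaryne whose inductively distorted triple bond is attacked at the distal carbon so that negative charge develops next to OMe, which puts O1 on C8a and C4 on C4a beside C5–OMe, the orientation that electrophilic chromenylation disfavours. The two SiMe3/OTf pairs of 5 are equivalent, so the first event needs no site control; over-reaction is then held back by electronics, because 5 has a triflate para to each C–Si bond whereas in 10 that position belongs to the electron-rich chromene, so 5 should be desilylated faster than 10 and about one equivalent of fluoride should stop at the mono-aryne stage. Chemoselectivity is secured by the excess of 6 (capture of 7 before ene reaction or oligomerisation), by the β,β-dimethyl terminus that disfavours [4+2] addition across the oxadiene, and by the intramolecular 6π closure of 9, which is faster than its capture by a second aryne.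

Step 4
Reactants: 10 5-methoxy-2,2-dimethyl-7-(trimethylsilyl)-2H-chromen-6-yl trifluoromethanesulfonate; 11 2-(4-methoxyphenyl)acetic acid
Product: 13 1-(7-hydroxy-5-methoxy-2,2-dimethyl-2H-chromen-6-yl)-2-(4-methoxyphenyl)ethan-1-one, via aryne 12 (not isolated)
Conditions: 11 (1.5 equiv), CsF (4 equiv), THF, 125 °C, sealed tube; then aq. NH4Cl
Reagents that add atoms: none
Why: Fluoride turns 10 into aryne 12; the carboxylate of 11 adds at C7 (remote from the 5-OMe, the same 3-alkoxyaryne rule), the C6 aryl anion attacks the ester carbonyl through a four-membered transition state, and the oxete alkoxide opens to the 2-acylphenoxide, protonated to 13 on work-up. This is the known formal insertion of arynes into the C(acyl)–O bond of carboxylic acids (o-hydroxyaryl ketone synthesis), favoured over simple O-arylation by the aprotic medium, excess fluoride base and high temperature. No stereocentre is formed, and the chromene, the ketone and both methyl ethers should be inert to CsF.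

## Compound list

1 | 2-methoxybenzene-1,3-diol | COc1c(O)cccc1O | starting material
2 | 4,6-dibromo-2-methoxybenzene-1,3-diol | COc1c(O)c(Br)cc(Br)c1O | intermediate
3 | 4,6-dibromo-2-methoxy-1,3-bis(trimethylsilyloxy)benzene | COc1c(O[Si](C)(C)C)c(Br)cc(Br)c1O[Si](C)(C)C | intermediate (not isolated)
4 | dilithium 2-methoxy-4,6-bis(trimethylsilyl)benzene-1,3-bis(olate) | [Li+].[Li+].COc1c([O-])c([Si](C)(C)C)cc([Si](C)(C)C)c1[O-] | intermediate (not isolated)
5 | 2-methoxy-4,6-bis(trimethylsilyl)-1,3-phenylene bis(trifluoromethanesulfonate) | COc1c(OS(=O)(=O)C(F)(F)F)c([Si](C)(C)C)cc([Si](C)(C)C)c1OS(=O)(=O)C(F)(F)F | intermediate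
6 | 3-methylbut-2-enal | CC(C)=CC=O | starting material
7 | 2-methoxy-6-(trimethylsilyl)-3,4-didehydrophenyl trifluoromethanesulfonate (aryne) | COC1=C(OS(=O)(=O)C(F)(F)F)C([Si](C)(C)C)=CC#C1 | intermediate (not isolated)
8 | 3-methoxy-2-(2-methylprop-1-en-1-yl)-5-(trimethylsilyl)-2H-benzo[b]oxet-4-yl trifluoromethanesulfonate (racemic) | COc1c(OS(=O)(=O)C(F)(F)F)c([Si](C)(C)C)cc2OC(C=C(C)C)c12 | intermediate (not isolated)
9 | (Z)-2-methoxy-3-(3-methylbut-2-en-1-ylidene)-4-oxo-6-(trimethylsilyl)cyclohexa-1,5-dien-1-yl trifluoromethanesulfonate | O=C1C=C([Si](C)(C)C)C(OS(=O)(=O)C(F)(F)F)=C(OC)/C1=C/C=C(C)C | intermediate (not isolated)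
10 | 5-methoxy-2,2-dimethyl-7-(trimethylsilyl)-2H-chromen-6-yl trifluoromethanesulfonate | COc1c(OS(=O)(=O)C(F)(F)F)c([Si](C)(C)C)cc2OC(C)(C)C=Cc12 | intermediate
11 | 2-(4-methoxyphenyl)acetic acid | COc1ccc(CC(=O)O)cc1 | starting material
12 | 6,7-didehydro-5-methoxy-2,2-dimethyl-2H-chromene (aryne) | COC1=C2C=CC(C)(C)OC2=CC#C1 | intermediate (not isolated)
13 | 1-(7-hydroxy-5-methoxy-2,2-dimethyl-2H-chromen-6-yl)-2-(4-methoxyphenyl)ethan-1-one | COc1ccc(CC(=O)c2c(O)cc3c(c2OC)C=CC(C)(C)O3)cc1 | target

## Step count and least certain steps

Total step count: 4. Longest linear sequence: 4 steps (1 → 2 → 5 → 10 → 13); 6 and 11 are commercial and enter directly.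

Step 3 (key step). The most likely failure is inefficient capture of aryne 7 by the weakly nucleophilic aldehyde oxygen. Ene reaction at the allylic methyls of 6, fluoride-induced self-condensation of 6 or aryne oligomerisation could then take over. A second risk is loss of site control, where desilylation of product 10 competes with that of 5 and leads to double annulation; this would be countered with sub-stoichiometric fluoride and recovery of 5. Fallback, from 5 back to 10: 5 would be treated with CsF (1.1 equiv) in DMF, so that aryne 7 inserts into the formamide C=O bond with the same regiochemistry. Hydrolytic work-up should give 3-formyl-4-hydroxy-2-methoxy-6-(trimethylsilyl)phenyl trifluoromethanesulfonate F1. Addition of 2-methylprop-1-enylmagnesium bromide (2.2 equiv, THF, −78 → 0 °C) should give 4-hydroxy-3-(1-hydroxy-3-methylbut-2-en-1-yl)-2-methoxy-6-(trimethylsilyl)phenyl trifluoromethanesulfonate F2 (racemic). Mild dehydration of F2 (catalytic PPTS or silica, toluene, 60–80 °C) should pass through quinone methide 9 and close to 10.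

Step 4. The C6 aryl anion may be protonated, or may take a proton from the acidic benzylic CH2 of the newly formed aryl ester, before it reaches the carbonyl group. This would divert the reaction to simple O-arylation with no C–C bond, and ketene or enolate chemistry of the arylacetate could follow. Fallback, from 10 back to 13: 10 would be treated with CsF (3 equiv) in DMF, and hydrolytic work-up should give 7-hydroxy-5-methoxy-2,2-dimethyl-2H-chromene-6-carbaldehyde F3 with the formyl group between OMe and OH. Addition of 4-methoxybenzylmagnesium chloride (2.5 equiv, THF, 0 °C) should give 6-[1-hydroxy-2-(4-methoxyphenyl)ethyl]-5-methoxy-2,2-dimethyl-2H-chromen-7-ol F4 (racemic). Oxidation of the benzylic alcohol with MnO2 (CH2Cl2, rt) should give 13.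

Step 2. After the first silyl migration the ring carries a phenoxide, so the second bromine–lithium exchange or the second O→C migration may be incomplete, or the aryllithium may be protonated, leaving mono-silylated material. Fallback, from 1 back to 5, replacing halogen–lithium exchange by carbamate-directed ortho-lithiation: 1 would be converted with diethylcarbamoyl chloride and NaH (THF) into 2-methoxy-1,3-phenylene bis(diethylcarbamate) F5. Lithiation with s-BuLi/TMEDA at −78 °C and TMSCl quench, carried out for each carbamate in turn (only C4 and C6 are free ortho positions), should give 2-methoxy-4,6-bis(trimethylsilyl)-1,3-phenylene bis(diethylcarbamate) F6. Reductive removal of the carbamoyl groups with LiAlH4 (THF, reflux) should give 2-methoxy-4,6-bis(trimethylsilyl)benzene-1,3-diol F7. Triflation of F7 (Tf2O, pyridine, CH2Cl2, 0 °C) should give 5.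

## Further compounds

F1 | step 3 | 3-formyl-4-hydroxy-2-methoxy-6-(trimethylsilyl)phenyl trifluoromethanesulfonate | COc1c(OS(=O)(=O)C(F)(F)F)c([Si](C)(C)C)cc(O)c1C=O
F2 | step 3 | 4-hydroxy-3-(1-hydroxy-3-methylbut-2-en-1-yl)-2-methoxy-6-(trimethylsilyl)phenyl trifluoromethanesulfonate (racemic) | COc1c(OS(=O)(=O)C(F)(F)F)c([Si](C)(C)C)cc(O)c1C(O)C=C(C)C
F3 | step 4 | 7-hydroxy-5-methoxy-2,2-dimethyl-2H-chromene-6-carbaldehyde | COc1c(C=O)c(O)cc2OC(C)(C)C=Cc12
F4 | step 4 | 6-[1-hydroxy-2-(4-methoxyphenyl)ethyl]-5-methoxy-2,2-dimethyl-2H-chromen-7-ol (racemic) | COc1ccc(CC(O)c2c(O)cc3OC(C)(C)C=Cc3c2OC)cc1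
F5 | step 2 | 2-methoxy-1,3-phenylene bis(diethylcarbamate) | CCN(CC)C(=O)Oc1cccc(OC(=O)N(CC)CC)c1OC
F6 | step 2 | 2-methoxy-4,6-bis(trimethylsilyl)-1,3-phenylene bis(diethylcarbamate) | COc1c(OC(=O)N(CC)CC)c([Si](C)(C)C)cc([Si](C)(C)C)c1OC(=O)N(CC)CC
F7 | step 2 | 2-methoxy-4,6-bis(trimethylsilyl)benzene-1,3-diol | COc1c(O)c([Si](C)(C)C)cc([Si](C)(C)C)c1O
A1 | alternative 1 | benzene-1,3,5-triol | Oc1cc(O)cc(O)c1
A2 | alternative 1 | 2-(4-methoxyphenyl)-1-(2,4,6-trihydroxyphenyl)ethan-1-one | COc1ccc(CC(=O)c2c(O)cc(O)cc2O)cc1
A3 | alternative 1 | 1-(5,7-dihydroxy-2,2-dimethyl-2H-chromen-6-yl)-2-(4-methoxyphenyl)ethan-1-one | COc1ccc(CC(=O)c2c(O)cc3OC(C)(C)C=Cc3c2O)cc1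
A4 | alternative 1 | 1-(5-hydroxy-7-methoxy-2,2-dimethyl-2H-chromen-6-yl)-2-(4-methoxyphenyl)ethan-1-one | COc1ccc(CC(=O)c2c(OC)cc3OC(C)(C)C=Cc3c2O)cc1
A5 | alternative 2 | 5,7-dihydroxy-3-(4-methoxyphenyl)-4H-chromen-4-one (biochanin A) | COc1ccc(cc1)C1=COc2cc(O)cc(O)c2C1=O
A6 | alternative 2 | 5-hydroxy-3-(4-methoxyphenyl)-7-[(2-methylbut-3-yn-2-yl)oxy]-4H-chromen-4-one | COc1ccc(cc1)C1=COc2cc(OC(C)(C)C#C)cc(O)c2C1=O
A7 | alternative 2 | 5-hydroxy-7-(4-methoxyphenyl)-2,2-dimethyl-2H,6H-pyrano[3,2-g]chromen-6-one | COc1ccc(cc1)C1=COc2cc3OC(C)(C)C=Cc3c(O)c2C1=O
A8 | alternative 2 | 5-methoxy-7-(4-methoxyphenyl)-2,2-dimethyl-2H,6H-pyrano[3,2-g]chromen-6-one | COc1ccc(cc1)C1=COc2cc3OC(C)(C)C=Cc3c(OC)c2C1=O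
A9 | alternative 3 | 5-methoxy-2,2-dimethyl-2H-chromen-7-yl diethylcarbamate | CCN(CC)C(=O)Oc1cc(OC)c2C=CC(C)(C)Oc2c1
A10 | alternative 3 | N-methoxy-2-(4-methoxyphenyl)-N-methylacetamide | COc1ccc(CC(=O)N(C)OC)cc1
A11 | alternative 3 | 5-methoxy-6-[2-(4-methoxyphenyl)acetyl]-2,2-dimethyl-2H-chromen-7-yl diethylcarbamate | CCN(CC)C(=O)Oc1cc2OC(C)(C)C=Cc2c(OC)c1C(=O)Cc1ccc(OC)cc1
A12 | alternative 3 | 5-methoxy-8-[2-(4-methoxyphenyl)acetyl]-2,2-dimethyl-2H-chromen-7-yl diethylcarbamate | CCN(CC)C(=O)Oc1cc(OC)c2C=CC(C)(C)Oc2c1C(=O)Cc1ccc(OC)cc1
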